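**Retrosynthetic overview**

1. Target 8 ⇐ 2'-hydroxychalcone 7 by an enantioselective 6-endo oxa-Michael closure, the same ring closure that chalcone isomerase performs. The pyranone ring and the C2 stereocentre are made last.
2. Chalcone 7 ⇐ paeonol 5 + benzofuran aldehyde 4 by Claisen–Schmidt condensation (the C6–C3–C6 chain).
3. Aldehyde 4 ⇐ 4-hydroxybenzaldehyde 1 + 4-vinylanisole 2 by a one-step dehydrogenative phenol–styrene [3+2] annulation. It forms the same ortho-C–C and O–C bonds as the oxidative coupling of a 4-hydroxyphenyl unit with a styrene unit in the plant.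
4. Ring order: furan ring (step 1), then the open chalcone (step 2), then the pyranone ring (step 3). No protecting groups are used.

The target stereocentre, C2 of the flavanone, is S as drawn in the SMILES.

In step 3 whichever thiourea, quinine- or quinidine-derived, delivers the (2S) enantiomer is taken; chiral HPLC and the ECD sign (positive band near 330 nm for 2S) show the sense.

**Route**

Step 1
Reactants: 1 4-hydroxybenzaldehyde; 2 4-vinylanisole (4-methoxystyrene, 3 equiv)
Product: 4 2-(4-methoxyphenyl)-1-benzofuran-5-carbaldehyde, via (E)-2-hydroxystilbene aldehyde 3 (not isolated)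
Conditions: Pd(OAc)2 (10 mol %), 1,10-phenanthroline (20 mol %), anhydrous Cu(OAc)2 (4.4 equiv), NaOAc (2 equiv), ClCH2CH2Cl, N2, sealed tube, 110 °C, 24 h; 2 added in three portions
Reagents that add atoms: none
Why: This is a dehydrogenative phenol–styrene annulation of the Fujiwara–Moritani (oxidative Heck) type, in which divalent palladium olefinates the position ortho to the phenol (β-selective, giving stilbene 3), 5-endo oxypalladation at the anisyl-stabilised benzylic carbon and β-hydride elimination close the furan, and zerovalent palladium is reoxidised after each of the two dehydrogenations by Cu(OAc)2 (four equivalents in all, ending as CuOAc and AcOH), so that with O2 and water kept out neither the aldehyde nor the styrene is oxidised; both ortho positions of 1 are equivalent.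

Step 2
Reactants: 4 2-(4-methoxyphenyl)-1-benzofuran-5-carbaldehyde; 5 paeonol (1-(2-hydroxy-4-methoxyphenyl)ethan-1-one, 1.1 equiv)
Product: 7 (E)-1-(2-hydroxy-4-methoxyphenyl)-3-[2-(4-methoxyphenyl)-1-benzofuran-5-yl]prop-2-en-1-one, via aldol adduct 6 (not isolated)
Conditions: KOH (50% aq, 8 equiv), EtOH–THF (3:1), 0 °C → rt, 36 h; then 1 M HCl, 0 °C, to pH 4–5; recrystallise (EtOH)
Reagents that add atoms: none
Why: In this Claisen–Schmidt (crossed aldol) condensation the non-enolisable aldehyde 4 captures the enolate of 5, E1cB dehydration of 6 gives only the (E)-enone, and in strong base the product sits as its 2'-phenolate, for which ring closure is reversible and disfavoured, so cold acidification returns the open chalcone.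

Step 3
Reactants: 7 (E)-1-(2-hydroxy-4-methoxyphenyl)-3-[2-(4-methoxyphenyl)-1-benzofuran-5-yl]prop-2-en-1-one
Product: 8 (2S)-7-methoxy-2-[2-(4-methoxyphenyl)-1-benzofuran-5-yl]-2,3-dihydro-4H-chromen-4-one
Conditions: 1-[3,5-bis(trifluoromethyl)phenyl]-3-(6'-methoxycinchonan-9-yl)thiourea (C29H28F6N4OS, 15 mol %, 9-epi-quinine or 9-epi-quinidine series, the one that gives 2S), PhCl, 0 °C → rt, 48–72 h, stopped at about 80% conversion (chiral HPLC); silica plug; recrystallise (EtOAc–heptane); recovered 7 recycled
Reagents that add atoms: none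
Why: This is an organocatalytic enantioselective intramolecular oxa-Michael addition (6-endo-trig, chalcone-isomerase-like) in which the quinuclidine nitrogen deprotonates the 2'-OH while the thiourea N–H pair binds the enone oxygen, so the chiral phenoxide–ammonium ion pair adds to the Si face of C-β under kinetic control and sets the single (2S) stereocentre in the last step, after which nothing can scramble it.

**Compound list**

1 | 4-hydroxybenzaldehyde | O=Cc1ccc(O)cc1 | starting material
2 | 4-vinylanisole (4-methoxystyrene) | C=Cc1ccc(OC)cc1 | starting material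
3 | (E)-4-hydroxy-3-[2-(4-methoxyphenyl)ethenyl]benzaldehyde (formed in the flask, not isolated) | COc1ccc(/C=C/c2cc(C=O)ccc2O)cc1 | intermediate
4 | 2-(4-methoxyphenyl)-1-benzofuran-5-carbaldehyde | COc1ccc(-c2cc3cc(C=O)ccc3o2)cc1 | intermediate
5 | paeonol, 1-(2-hydroxy-4-methoxyphenyl)ethan-1-one | CC(=O)c1ccc(OC)cc1O | starting material
6 | racemic 3-hydroxy-1-(2-hydroxy-4-methoxyphenyl)-3-[2-(4-methoxyphenyl)-1-benzofuran-5-yl]propan-1-one (aldol adduct, not isolated) | COc1ccc(-c2cc3cc(C(O)CC(=O)c4ccc(OC)cc4O)ccc3o2)cc1 | intermediate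
7 | (E)-1-(2-hydroxy-4-methoxyphenyl)-3-[2-(4-methoxyphenyl)-1-benzofuran-5-yl]prop-2-en-1-one | COc1ccc(-c2cc3cc(/C=C/C(=O)c4ccc(OC)cc4O)ccc3o2)cc1 | intermediate
8 | (2S)-7-methoxy-2-[2-(4-methoxyphenyl)-1-benzofuran-5-yl]-2,3-dihydro-4H-chromen-4-one | COc1ccc(-c2cc3cc([C@@H]4CC(=O)c5ccc(OC)cc5O4)ccc3o2)cc1 | target

**Step count**

Total steps: 3. Longest linear sequence: 3 (1 → 4 → 7 → 8); 2 and 5 enter in steps 1 and 2.

**Steps most likely to fail, with fallbacks**

Most at risk is step 3. The oxa-Michael closure of an unactivated 2'-hydroxychalcone is reversible, and the same catalyst can erode the ee by retro-addition. The electron-rich 4'-methoxy ring also lowers the electrophilicity of the enone. If the ee stays low even after recrystallisation, the enone is activated with an ester so that the closure becomes fast and essentially irreversible. The fallback sets out from aldehyde 4. Commercial methyl 2-hydroxy-4-methoxybenzoate is treated with the lithium enolate of tert-butyl acetate (LiN(iPr)2, 4 equiv, THF, −78 → 0 °C, crossed Claisen) to give tert-butyl 3-(2-hydroxy-4-methoxyphenyl)-3-oxopropanoate F5. Knoevenagel condensation of F5 with 4 (piperidine/AcOH cat., toluene, 4 Å sieves, rt) gives tert-butyl 2-(2-hydroxy-4-methoxybenzoyl)-3-[2-(4-methoxyphenyl)-1-benzofuran-5-yl]prop-2-enoate F6. The thiourea (10 mol %, toluene, −25 °C), in the pseudo-enantiomeric form chosen for the 2S ester, closes it to tert-butyl (2S)-7-methoxy-2-[2-(4-methoxyphenyl)-1-benzofuran-5-yl]-4-oxochromane-3-carboxylate F7. TsOH·H2O in the same pot (toluene, 80 °C) removes the ester by loss of isobutene and decarboxylation without touching C2, and the sequence comes back to the route at 8.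

Second is step 1. The acidic, electron-poor phenol 1 may be palladated only slowly, and oligomerisation or oxidative homocoupling of the electron-rich styrene 2 may then outrun the annulation. The benzofuran is then built from a pre-halogenated phenol. The fallback sets out from 1. Iodination (NIS, AcOH, rt) gives 4-hydroxy-3-iodobenzaldehyde F1. Sonogashira coupling with commercial 4-ethynylanisole (PdCl2(PPh3)2 2 mol %, CuI 4 mol %, Et3N, DMF, 70 °C) gives 4-hydroxy-3-[(4-methoxyphenyl)ethynyl]benzaldehyde F2. F2 cyclises 5-endo-dig in the same flask, and the sequence comes back to the route at 4.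

Third is step 2. The phenolate of 5 makes a sluggish enolate, aldehyde 4 is poorly soluble, and some racemic flavanone can form on work-up. The condensation is then run on the protected ketone. The fallback sets out from 5. Protection (NaH, MOMCl, DMF, 0 °C) gives 1-[4-methoxy-2-(methoxymethoxy)phenyl]ethan-1-one F3. Claisen–Schmidt condensation with 4 (KOH, EtOH–THF, rt) gives (E)-1-[4-methoxy-2-(methoxymethoxy)phenyl]-3-[2-(4-methoxyphenyl)-1-benzofuran-5-yl]prop-2-en-1-one F4, which cannot cyclise. Brief acidic methanolysis (3 M HCl, MeOH, 50 °C, 20 min) frees the phenol, and the sequence comes back to the route at 7, which is recrystallised before step 3.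

**Further compounds**

F1 | step 1 | 4-hydroxy-3-iodobenzaldehyde | O=Cc1ccc(O)c(I)c1
F2 | step 1 | 4-hydroxy-3-[(4-methoxyphenyl)ethynyl]benzaldehyde | COc1ccc(C#Cc2cc(C=O)ccc2O)cc1
F3 | step 2 | 1-[4-methoxy-2-(methoxymethoxy)phenyl]ethan-1-one | CC(=O)c1ccc(OC)cc1OCOC
F4 | step 2 | (E)-1-[4-methoxy-2-(methoxymethoxy)phenyl]-3-[2-(4-methoxyphenyl)-1-benzofuran-5-yl]prop-2-en-1-one | COCOc1cc(OC)ccc1C(=O)/C=C/c1ccc2oc(-c3ccc(OC)cc3)cc2c1
F5 | step 3 | tert-butyl 3-(2-hydroxy-4-methoxyphenyl)-3-oxopropanoate | COc1ccc(C(=O)CC(=O)OC(C)(C)C)c(O)c1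
F6 | step 3 | tert-butyl 2-(2-hydroxy-4-methoxybenzoyl)-3-[2-(4-methoxyphenyl)-1-benzofuran-5-yl]prop-2-enoate (E/Z mixture) | COc1ccc(-c2cc3cc(C=C(C(=O)OC(C)(C)C)C(=O)c4ccc(OC)cc4O)ccc3o2)cc1
F7 | step 3 | tert-butyl (2S)-7-methoxy-2-[2-(4-methoxyphenyl)-1-benzofuran-5-yl]-4-oxochromane-3-carboxylate (C3 epimers and enol) | COc1ccc(-c2cc3cc([C@@H]4C(C(=O)OC(C)(C)C)C(=O)c5ccc(OC)cc5O4)ccc3o2)cc1
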